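## The problem

The target is a tridepside. Three substituted benzoyl units (rings A, B and C) are joined head to tail by two aryl ester bonds, each between a di-ortho-substituted benzoic acid and the 4-hydroxyl of the next ring. There is no stereocentre, so the difficulty lies in the order of bond formation and in telling the oxygens apart. The aryl ester links are cleaved or scrambled by hydroxide, alkoxides, amines and strong Lewis acids, and the free ortho-oxygenated benzoic acid can lose CO2 on heating. The last operations must therefore be neutral and mild, which points to benzyl groups and hydrogenolysis. Rings A and B are orsellinate units: their 4-hydroxyl is the reactive one and the 2-hydroxyl is hydrogen-bonded to the carbonyl, so the acylation pattern of ring B follows innate reactivity. Ring C does not: its C2 oxygen (ortho to the carboxyl) is methylated and its C4 oxygen acylated, whereas alkylation of an orsellinate goes to O4 first. The feature that opens a way round this is a mapping of ring C onto a 2-pyrone. Ring C atoms C1 (carboxyl), C2 (methoxy), C3 (H) and C6 (methyl) coincide with C5, C4, C3 and C6 of a 4-methoxy-6-methyl-2-pyrone-5-carboxylate. C4 with its oxygen and C5 can then come from a two-carbon ketene acetal, so the two oxygens of ring C originate in different reactants.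

## Retrosynthesis

**Target 20 to 19.** The three benzyl C–O bonds are cut (two ethers on ring A, the ester on ring C), leading back to the tridepside 19. Methyl or acyl protection would need base or Lewis acid for removal, which the depside bonds would not survive. The forward reaction is a hydrogenolysis that must leave both aryl esters untouched.

**19 to 18 and 12.** The ester bond between the ring B carbonyl and the ring C oxygen is cut. Cutting here, rather than at the A–B ester, separates the part that comes from orsellinic acid (didepside acid 18) from the ring that must be built (phenol 12). Cutting A–B last would need a B–C didepside with a free ring B 4-hydroxyl, hence an extra orthogonal group on ring B. The forward reaction asks a hindered acid with a free, chelated ortho-hydroxyl to acylate the single hydroxyl of 12.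

**18 to 17, then 15 and 16.** The allyl–oxygen bond of ester 17 is cut, then the A–B ester bond, giving acid 15 and allyl orsellinate 16. Allyl is chosen because it must differ from the benzyl groups kept to the end and must come off under neutral conditions; methyl or tert-butyl esters would need hydroxide or strong acid. The forward coupling must acylate the 4-hydroxyl of 16 and not the chelated 2-hydroxyl.

**15 and 16 to 13.** Acid 15 goes back through its benzyl ester 14 to orsellinic acid 13 (perbenzylation, then saponification). Ester 16 comes from 13 by carboxylate alkylation. One purchased acid thus supplies both rings A and B.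

**12 to 11, then 5 and 8 (key cut).** After the silicon–oxygen cut, ring C of 11 is opened at C3–C4 and C5–C6, giving pyrone 5 and ketene acetal 8. The neighbouring option is to make 12 from 13 by masking O4, methylating the chelated O2 and unmasking, which works against the innate order and costs three protecting-group operations. The ring cut instead places methoxy, carboxyl and methyl on a monocyclic pyrone and brings the second oxygen in with a two-carbon reagent. The forward reaction must bond the methylene of 8 to pyrone C6 and the acetal carbon to C3, then lose CO2 (through lactone 9) and silanol (from diene 10).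

**5 to 4, 3, then 1 and 2.** The O–methyl bond is cut (5 to 4), then the lactone C–O bond between O1 and C2 (4 to 3), then the C–C bond to the acetyl group (3 to 1 and 2). Dibenzyl 3-oxopentanedioate 1 supplies pyrone C2 to C5 and the ester; acetyl chloride 2 supplies C6 and its methyl. The forward steps need mono-C-acylation, one lactonisation mode and O-methylation at the C4 oxygen.

**8 to 7 to 6.** The two silicon–oxygen bonds are cut in turn, leading to silyl acetate 7 and acetic acid 6. The forward enolate silylation must occur on oxygen, not carbon.

## Roads not taken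

**Alternative 1: biomimetic fold closing ring A.** The cut is the ring A bond between the carboxyl-bearing and the methyl-bearing carbon, which opens ring A to the aryl 3,5,7-trioxooctanoate A2, already esterified to ring B of a B–C didepside. In the forward step C2 of the chain adds to the C7 ketone and two dehydrations give A1, with free ring A phenols.
- Merits: ring A needs no protection, the A–B ester is made from an unhindered aliphatic acid, and only hydrogenolysis follows.
- Weak points: a triketo ester of a phenol is a strongly activated ester. Lactonisation of the C5 enol onto C1, or Claisen closure from C6, would each expel the didepside phenol, and the aldol mode has to win against both under enolising conditions that also threaten the B–C ester.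
- Comparison: it is better than the chosen plan in protecting-group economy on ring A (steps 8 and 9 would disappear). But ring A is the one ring that can be bought as 13, and this route leaves the ring C problem unsolved, since it still needs 12 or an equivalent. The chosen plan offers in return ester formations of a precedented type only, and a key step spent on the ring that cannot be derived from 13 directly.

**Alternative 2: carbonylative union of rings B and C.** The cut removes both bonds at the B–C carbonyl carbon. In the forward step the aryl iodide A4, carbon monoxide and phenol 12 combine on a palladium catalyst (Pd(OAc)2 with a bisphosphine, amine base) to give A3.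
- Merits: no ring B carboxylic acid has to be unmasked and activated, and the ring B 2-hydroxyl is a benzyl ether, so self-acylation cannot occur. In this respect it is better than step 13 of the chosen plan.
- Weak points: the iodine is flanked by methyl and benzyloxy, so capture of the hindered acyl–palladium species by a phenoxide should be slow. The base and phenoxide at elevated temperature can transfer the ring A acyl group of A4 to 12. The two hydroxyls of the iodo-orcinol precursor of A4 must be told apart without a chelating carbonyl. The route also still needs 12.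
- Comparison: it answers the last ester bond, not the substitution problem of ring C, and could be grafted onto the chosen route. The chosen plan offers in return both rings A and B from 13 with innate 4-hydroxyl selectivity, no CO, and an acylation method known to tolerate the free ortho-hydroxyl.

**Alternative 3: Danheiser benzannulation of ring B.** Ring B is taken apart into the diazoketone A6, which already carries ring C as its aryl ester, and the siloxyalkyne A7. On irradiation, Wolff rearrangement gives a vinylketene; (2+2) addition to A7, four-electron ring opening and six-electron closure give A5, with free 2-hydroxyl and silylated 4-hydroxyl.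
- Merits: the two ring B oxygens are differentiated by construction, the B–C ester is made at an unhindered acyclic stage, and the silyl ether is a clean handle for the last acylation. In these respects it equals or betters the chosen endgame.
- Weak points: ring B has exactly the pattern that 13 gives through innate reactivity, so the annulation solves a problem that does not exist there. A6 and A7 are sensitive and each needs several steps, the step is photochemical, and ring C must be made beforehand because A6 contains it.
- Comparison: the idea of differentiating oxygens by building the ring is the same as in the chosen plan, but applied to the ring that does not need it. The chosen plan applies it to ring C and offers a thermal key step and short access from catalogue compounds.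

Key step: step 6

## Route

Remark: dibenzyl 3-oxopentanedioate 1 is treated as a catalogue compound. Cycloadduct 9 forms as a racemate whose two bridgehead stereocentres vanish on aromatisation, so its SMILES carries no stereodescriptors.

Step 1
Reactants: 1 dibenzyl 3-oxopentanedioate; 2 acetyl chloride
Product: 3 dibenzyl 2-acetyl-3-oxopentanedioate
Conditions: MgCl2, pyridine, CH2Cl2, 0 °C to rt; aq. HCl work-up
Reagents that add atoms: none
Why: Magnesium-chelate-directed C-acylation of a 1,3-dicarbonyl compound (Rathke conditions); the more acidic tricarbonyl product stays bound as its magnesium chelate, which should prevent a second acylation at the other methylene.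

Step 2
Reactants: 3 dibenzyl 2-acetyl-3-oxopentanedioate
Product: 4 benzyl 4-hydroxy-6-methyl-2-oxo-2H-pyran-5-carboxylate
Conditions: DBU, PhMe, reflux; aq. HCl work-up
Reagents that add atoms: none
Why: Base-mediated lactonisation of a 3,5-dioxo ester to a 4-hydroxy-2-pyrone; the enolate oxygen of the acetyl group attacks the distal benzyl ester in the only six-membered lactonisation available and benzyl alcohol is expelled; the competing Claisen carbocyclisation from the acetyl methyl would need a dianion that DBU does not form.

Step 3
Reactants: 4 benzyl 4-hydroxy-6-methyl-2-oxo-2H-pyran-5-carboxylate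
Product: 5 benzyl 4-methoxy-6-methyl-2-oxo-2H-pyran-5-carboxylate
Conditions: Me2SO4, K2CO3, acetone, reflux
Reagents that add atoms: dimethyl sulfate, COS(=O)(=O)OC
Why: O-alkylation of the vinylogous acid; with dimethyl sulfate and carbonate in acetone 4-hydroxy-2-pyrones are expected to give the 4-methoxy-2-pyrone rather than the 2-methoxy-4-pyrone or the C3-methyl compound, and the lactone and benzyl ester are inert.

Step 4
Reactants: 6 acetic acid
Product: 7 tert-butyldimethylsilyl acetate
Conditions: TBSCl, Et3N, CH2Cl2, 0 °C to rt; filtration, distillation
Reagents that add atoms: tert-butyldimethylsilyl chloride, CC(C)(C)[Si](C)(C)Cl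
Why: Silylation of a carboxylate to the silyl ester; non-aqueous isolation keeps the moisture-sensitive ester intact.

Step 5
Reactants: 7 tert-butyldimethylsilyl acetate
Product: 8 1,1-bis(tert-butyldimethylsilyloxy)ethene
Conditions: LiN(iPr)2, THF, −78 °C; TBSCl, DMPU, −78 °C to rt; pentane extraction, distillation
Reagents that add atoms: tert-butyldimethylsilyl chloride, CC(C)(C)[Si](C)(C)Cl
Why: Kinetic enolisation of the silyl ester and O-silylation of the lithium enolate (formation of a bis-silyl ketene acetal in the manner of Ainsworth); the bulky silyl chloride with a dipolar cosolvent should favour silylation on oxygen over carbon.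

Step 6
Reactants: 5 benzyl 4-methoxy-6-methyl-2-oxo-2H-pyran-5-carboxylate; 8 1,1-bis(tert-butyldimethylsilyloxy)ethene
Product: 11 benzyl 4-(tert-butyldimethylsilyloxy)-2-methoxy-6-methylbenzoate, via bridged lactone cycloadduct 9 (not isolated), via bis(silyloxy)cyclohexadiene 10 (not isolated)
Conditions: 8 (3 equiv), PhMe, 110 °C, sealed tube
Reagents that add atoms: none
Why: Inverse-electron-demand Diels–Alder reaction of a 2-pyrone with a ketene acetal followed by cycloreversion, the reaction type by which coumalate esters and ketene acetals give para-oxygenated benzoates. The electron-poor diene C3=C4–C5=C6 of 5 takes up the electron-rich alkene of 8: the methylene carbon bonds to pyrone C6 and the acetal carbon to C3, either in one event or by conjugate addition at C6 followed by closure of the dienolate carbon C3 onto the silyloxy-stabilised cation. Ring C is closed in this (4+2) mode as the bridged lactone 9, whose two bridgehead stereocentres arise as a racemate and are both destroyed afterwards, so no stereocontrol is needed. Retro-Diels–Alder loss of CO2 from 9 gives the cyclohexadiene 10, and elimination of tert-butyldimethylsilanol across the geminal bis(silyloxy) carbon and the neighbouring methylene aromatises it to 11. The one selectivity required is regiochemical: C6 is the β-carbon of the 5-carboxylate and the δ-carbon of the lactone carbonyl and so the most electrophilic terminus, whereas C3 is an α-carbon and C4 is deactivated by its methoxy group. The methoxy oxygen comes from the pyrone and the silyloxy oxygen from 8, so the two ring C oxygens are distinguished by construction. Adventitious loss of the silyl group would give 12, the product of the next step, and costs nothing.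

Step 7
Reactants: 11 benzyl 4-(tert-butyldimethylsilyloxy)-2-methoxy-6-methylbenzoate
Product: 12 benzyl 4-hydroxy-2-methoxy-6-methylbenzoate
Conditions: Bu4NF, AcOH, THF, 0 °C
Reagents that add atoms: none
Why: Fluoride cleavage of an aryl silyl ether; buffering with acetic acid keeps the medium near neutral so that the benzyl ester is not attacked.

Step 8
Reactants: 13 orsellinic acid (2,4-dihydroxy-6-methylbenzoic acid)
Product: 14 benzyl 2,4-bis(benzyloxy)-6-methylbenzoate
Conditions: BnBr (excess), K2CO3, DMF, rt to 60 °C
Reagents that add atoms: benzyl bromide, BrCc1ccccc1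
Why: Williamson alkylation of the carboxylate and both phenoxides; the carboxylate is esterified first at room temperature, which removes the risk of decarboxylation, and warming in DMF then alkylates the chelated 2-hydroxyl.

Step 9
Reactants: 14 benzyl 2,4-bis(benzyloxy)-6-methylbenzoate
Product: 15 2,4-bis(benzyloxy)-6-methylbenzoic acid
Conditions: KOH, DMSO–H2O, 90 °C; then aq. HCl
Reagents that add atoms: potassium hydroxide, [K+].[OH-]
Why: Saponification of a di-ortho-substituted benzoate, which needs forcing conditions; the aryl benzyl ethers are inert to hydroxide.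

Step 10
Reactants: 13 orsellinic acid (2,4-dihydroxy-6-methylbenzoic acid)
Product: 16 allyl 2,4-dihydroxy-6-methylbenzoate
Conditions: allyl bromide (1.05 equiv), KHCO3, DMF, rt
Reagents that add atoms: allyl bromide, C=CCBr
Why: Alkylation of the carboxylate under hydrogen carbonate, which does not ionise the phenols appreciably; the same conditions are the standard entry to benzyl orsellinate.

Step 11
Reactants: 15 2,4-bis(benzyloxy)-6-methylbenzoic acid; 16 allyl 2,4-dihydroxy-6-methylbenzoate
Product: 17 allyl 4-{[2,4-bis(benzyloxy)-6-methylbenzoyl]oxy}-2-hydroxy-6-methylbenzoate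
Conditions: (CF3CO)2O, PhMe, 0 °C to rt
Reagents that add atoms: none
Why: Trifluoroacetic anhydride-mediated depside esterification through the mixed anhydride (acylium character) of the electron-rich hindered acid; the 4-hydroxyl of 16 is free and nucleophilic, while the 2-hydroxyl is hydrogen-bonded to the ester carbonyl and flanked by it, so acylation should occur at O4.

Step 12
Reactants: 17 allyl 4-{[2,4-bis(benzyloxy)-6-methylbenzoyl]oxy}-2-hydroxy-6-methylbenzoate
Product: 18 4-{[2,4-bis(benzyloxy)-6-methylbenzoyl]oxy}-2-hydroxy-6-methylbenzoic acid
Conditions: Pd(PPh3)4 (cat.), N-methylaniline, THF, rt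
Reagents that add atoms: none
Why: Tsuji–Trost deallylation: zerovalent palladium ionises the allyl ester to a π-allyl complex and the carboxylate, and the weakly nucleophilic amine traps the allyl group without attacking the aryl ester; benzyl ethers are untouched.

Step 13
Reactants: 18 4-{[2,4-bis(benzyloxy)-6-methylbenzoyl]oxy}-2-hydroxy-6-methylbenzoic acid; 12 benzyl 4-hydroxy-2-methoxy-6-methylbenzoate
Product: 19 benzyl 4-({4-[(2,4-bis(benzyloxy)-6-methylbenzoyl)oxy]-2-hydroxy-6-methylbenzoyl}oxy)-2-methoxy-6-methylbenzoate
Conditions: (CF3CO)2O, PhMe, rt
Reagents that add atoms: none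
Why: Second trifluoroacetic anhydride-mediated esterification; 12 offers a single unhindered hydroxyl, while the ortho-hydroxyl of 18 is chelated and hindered, as in the established couplings of ortho-hydroxybenzoic acids in depside synthesis; any aryl trifluoroacetate formed is hydrolysed on work-up.

Step 14
Reactants: 19 benzyl 4-({4-[(2,4-bis(benzyloxy)-6-methylbenzoyl)oxy]-2-hydroxy-6-methylbenzoyl}oxy)-2-methoxy-6-methylbenzoate
Product: 20 4-({4-[(2,4-dihydroxy-6-methylbenzoyl)oxy]-2-hydroxy-6-methylbenzoyl}oxy)-2-methoxy-6-methylbenzoic acid
Conditions: H2 (1 atm), 10% Pd/C, EtOAc, rt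
Reagents that add atoms: none
Why: Hydrogenolysis of two aryl benzyl ethers and one benzyl ester; the aryl ester bonds are not benzylic and should survive, and neutral conditions at room temperature avoid depside cleavage and decarboxylation.

## Compound list

1 | dibenzyl 3-oxopentanedioate | O=C(CC(=O)OCc1ccccc1)CC(=O)OCc1ccccc1 | starting material
2 | acetyl chloride | CC(=O)Cl | starting material
3 | dibenzyl 2-acetyl-3-oxopentanedioate (enolised, no defined stereocentre) | CC(=O)C(C(=O)OCc1ccccc1)C(=O)CC(=O)OCc1ccccc1 | intermediate
4 | benzyl 4-hydroxy-6-methyl-2-oxo-2H-pyran-5-carboxylate | Cc1oc(=O)cc(O)c1C(=O)OCc1ccccc1 | intermediate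
5 | benzyl 4-methoxy-6-methyl-2-oxo-2H-pyran-5-carboxylate | COc1cc(=O)oc(C)c1C(=O)OCc1ccccc1 | intermediate
6 | acetic acid | CC(=O)O | starting material
7 | tert-butyldimethylsilyl acetate | CC(=O)O[Si](C)(C)C(C)(C)C | intermediate
8 | 1,1-bis(tert-butyldimethylsilyloxy)ethene | C=C(O[Si](C)(C)C(C)(C)C)O[Si](C)(C)C(C)(C)C | intermediate
9 | benzyl 8,8-bis(tert-butyldimethylsilyloxy)-5-methoxy-1-methyl-3-oxo-2-oxabicyclo[2.2.2]oct-5-ene-6-carboxylate (racemic, not isolated) | COC1=C(C(=O)OCc2ccccc2)C2(C)CC(O[Si](C)(C)C(C)(C)C)(O[Si](C)(C)C(C)(C)C)C1C(=O)O2 | intermediate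
10 | benzyl 4,4-bis(tert-butyldimethylsilyloxy)-6-methoxy-2-methylcyclohexa-1,5-diene-1-carboxylate (not isolated) | COC1=CC(O[Si](C)(C)C(C)(C)C)(O[Si](C)(C)C(C)(C)C)CC(C)=C1C(=O)OCc1ccccc1 | intermediate
11 | benzyl 4-(tert-butyldimethylsilyloxy)-2-methoxy-6-methylbenzoate | COc1cc(O[Si](C)(C)C(C)(C)C)cc(C)c1C(=O)OCc1ccccc1 | intermediate
12 | benzyl 4-hydroxy-2-methoxy-6-methylbenzoate | COc1cc(O)cc(C)c1C(=O)OCc1ccccc1 | intermediate
13 | orsellinic acid (2,4-dihydroxy-6-methylbenzoic acid) | Cc1cc(O)cc(O)c1C(=O)O | starting material
14 | benzyl 2,4-bis(benzyloxy)-6-methylbenzoate | Cc1cc(OCc2ccccc2)cc(OCc2ccccc2)c1C(=O)OCc1ccccc1 | intermediate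
15 | 2,4-bis(benzyloxy)-6-methylbenzoic acid | Cc1cc(OCc2ccccc2)cc(OCc2ccccc2)c1C(=O)O | intermediate
16 | allyl 2,4-dihydroxy-6-methylbenzoate | Cc1cc(O)cc(O)c1C(=O)OCC=C | intermediate
17 | allyl 4-{[2,4-bis(benzyloxy)-6-methylbenzoyl]oxy}-2-hydroxy-6-methylbenzoate | Cc1cc(OC(=O)c2c(C)cc(OCc3ccccc3)cc2OCc2ccccc2)cc(O)c1C(=O)OCC=C | intermediate
18 | 4-{[2,4-bis(benzyloxy)-6-methylbenzoyl]oxy}-2-hydroxy-6-methylbenzoic acid | Cc1cc(OC(=O)c2c(C)cc(OCc3ccccc3)cc2OCc2ccccc2)cc(O)c1C(=O)O | intermediate
19 | benzyl 4-({4-[(2,4-bis(benzyloxy)-6-methylbenzoyl)oxy]-2-hydroxy-6-methylbenzoyl}oxy)-2-methoxy-6-methylbenzoate | COc1cc(OC(=O)c2c(C)cc(OC(=O)c3c(C)cc(OCc4ccccc4)cc3OCc3ccccc3)cc2O)cc(C)c1C(=O)OCc1ccccc1 | intermediate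
20 | 4-({4-[(2,4-dihydroxy-6-methylbenzoyl)oxy]-2-hydroxy-6-methylbenzoyl}oxy)-2-methoxy-6-methylbenzoic acid | COc1cc(OC(=O)c2c(C)cc(OC(=O)c3c(C)cc(O)cc3O)cc2O)cc(C)c1C(=O)O | target

## Step count and uncertain steps

Total: 14 steps. Longest linear sequence: 7 steps (1, 2, 3, 6, 7, 13, 14). The didepside branch (8, 9, 11, 12) and the ketene acetal branch (4, 5) run in parallel.

**Step 6 (key step).** The 4-methoxy group lowers the electrophilicity of the diene and the 6-methyl group hinders bond formation at C6. The cycloaddition may therefore be slower than decomposition of the ketene acetal (silyl migration from oxygen to carbon, hydrolysis by traces of water). Conjugate addition with silyl transfer but without closure of the second bond is a second possible failure. Fallback: abandon the pyrone and reach the same phenol by protecting-group chemistry, setting out from 13 and coming back at 12.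
- 13 is esterified (BnBr, KHCO3, DMF) to benzyl 2,4-dihydroxy-6-methylbenzoate F1.
- The non-chelated 4-hydroxyl is allylated (allyl bromide, 1 equiv, K2CO3, acetone) to benzyl 4-(allyloxy)-2-hydroxy-6-methylbenzoate F2.
- The chelated hydroxyl is methylated (MeI, K2CO3, DMF) to benzyl 4-(allyloxy)-2-methoxy-6-methylbenzoate F3.
- The allyl ether is removed (Pd(PPh3)4, morpholine, THF) to give 12.

**Step 13.** Activation of an acid with a free ortho-hydroxyl may lead to self-acylation and oligomers, or to acyl migration across the existing depside bond under the acidic conditions. Fallback: mask the hydroxyl before unveiling the acid, setting out from 17 and coming back at 20.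
- 17 is benzylated (BnBr, K2CO3, DMF, rt) to allyl 2-(benzyloxy)-4-{[2,4-bis(benzyloxy)-6-methylbenzoyl]oxy}-6-methylbenzoate F4.
- Deallylation as in step 12 gives 2-(benzyloxy)-4-{[2,4-bis(benzyloxy)-6-methylbenzoyl]oxy}-6-methylbenzoic acid F5.
- Esterification with 12 ((CF3CO)2O, PhMe), now with no free hydroxyl on the acid, gives benzyl 4-({2-(benzyloxy)-4-[(2,4-bis(benzyloxy)-6-methylbenzoyl)oxy]-6-methylbenzoyl}oxy)-2-methoxy-6-methylbenzoate F6.
- Hydrogenolysis under the conditions of step 14 gives 20.

**Step 2.** The stabilised tricarbonyl anion may be too unreactive to close, or retro-Claisen loss of the acetyl group may compete. Fallback: form the pyrone by a different bond set. This one does not set out from a compound of the route; it bypasses 1, 2 and 3 and comes back at 4. Purchased benzyl 3-oxobutanoate F7 is condensed with malonyl dichloride (ClC(=O)CC(=O)Cl; CH2Cl2, rt to reflux) by C-acylation at the active methylene and O-acylation of the enol, with loss of HCl, to give 4.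

**Step 11.** Site selectivity between the 4- and 2-hydroxyl of 16 may be incomplete, and the allyl ester adds a palladium step that a free phenol could disturb. Fallback: mask the ring B carboxyl as an aldehyde, setting out from 15 and coming back at 18.
- 15 acylates purchased 2,4-dihydroxy-6-methylbenzaldehyde F8 ((CF3CO)2O, PhMe), whose 2-hydroxyl is even more strongly chelated, to give 4-formyl-3-hydroxy-5-methylphenyl 2,4-bis(benzyloxy)-6-methylbenzoate F9.
- Pinnick oxidation (NaClO2, NaH2PO4, 2-methylbut-2-ene, t-BuOH–H2O) gives 18.

## Further compounds

F1 | step 6 | benzyl 2,4-dihydroxy-6-methylbenzoate | Cc1cc(O)cc(O)c1C(=O)OCc1ccccc1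
F2 | step 6 | benzyl 4-(allyloxy)-2-hydroxy-6-methylbenzoate | Cc1cc(OCC=C)cc(O)c1C(=O)OCc1ccccc1
F3 | step 6 | benzyl 4-(allyloxy)-2-methoxy-6-methylbenzoate | COc1cc(OCC=C)cc(C)c1C(=O)OCc1ccccc1
F4 | step 13 | allyl 2-(benzyloxy)-4-{[2,4-bis(benzyloxy)-6-methylbenzoyl]oxy}-6-methylbenzoate | Cc1cc(OC(=O)c2c(C)cc(OCc3ccccc3)cc2OCc2ccccc2)cc(OCc2ccccc2)c1C(=O)OCC=C
F5 | step 13 | 2-(benzyloxy)-4-{[2,4-bis(benzyloxy)-6-methylbenzoyl]oxy}-6-methylbenzoic acid | Cc1cc(OC(=O)c2c(C)cc(OCc3ccccc3)cc2OCc2ccccc2)cc(OCc2ccccc2)c1C(=O)O
F6 | step 13 | benzyl 4-({2-(benzyloxy)-4-[(2,4-bis(benzyloxy)-6-methylbenzoyl)oxy]-6-methylbenzoyl}oxy)-2-methoxy-6-methylbenzoate | COc1cc(OC(=O)c2c(C)cc(OC(=O)c3c(C)cc(OCc4ccccc4)cc3OCc3ccccc3)cc2OCc2ccccc2)cc(C)c1C(=O)OCc1ccccc1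
F7 | step 2 | benzyl 3-oxobutanoate | CC(=O)CC(=O)OCc1ccccc1
F8 | step 11 | 2,4-dihydroxy-6-methylbenzaldehyde | Cc1cc(O)cc(O)c1C=O
F9 | step 11 | 4-formyl-3-hydroxy-5-methylphenyl 2,4-bis(benzyloxy)-6-methylbenzoate | Cc1cc(OC(=O)c2c(C)cc(OCc3ccccc3)cc2OCc2ccccc2)cc(O)c1C=O
A1 | alternative 1 | benzyl 4-({2-(benzyloxy)-4-[(2,4-dihydroxy-6-methylbenzoyl)oxy]-6-methylbenzoyl}oxy)-2-methoxy-6-methylbenzoate | Cc1cc(O)cc(O)c1C(=O)Oc1cc(C)c(C(=O)Oc2cc(C)c(C(=O)OCc3ccccc3)c(OC)c2)c(OCc2ccccc2)c1
A2 | alternative 1 | benzyl 4-({2-(benzyloxy)-6-methyl-4-[(3,5,7-trioxooctanoyl)oxy]benzoyl}oxy)-2-methoxy-6-methylbenzoate | CC(=O)CC(=O)CC(=O)CC(=O)Oc1cc(C)c(C(=O)Oc2cc(C)c(C(=O)OCc3ccccc3)c(OC)c2)c(OCc2ccccc2)c1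
A3 | alternative 2 | benzyl 4-({2-(benzyloxy)-4-[(2,4-bis(benzyloxy)-6-methylbenzoyl)oxy]-6-methylbenzoyl}oxy)-2-methoxy-6-methylbenzoate | COc1cc(OC(=O)c2c(C)cc(OC(=O)c3c(C)cc(OCc4ccccc4)cc3OCc3ccccc3)cc2OCc2ccccc2)cc(C)c1C(=O)OCc1ccccc1
A4 | alternative 2 | 3-(benzyloxy)-4-iodo-5-methylphenyl 2,4-bis(benzyloxy)-6-methylbenzoate | Cc1cc(OC(=O)c2c(C)cc(OCc3ccccc3)cc2OCc2ccccc2)cc(OCc2ccccc2)c1I
A5 | alternative 3 | benzyl 4-{[2-hydroxy-6-methyl-4-(triisopropylsilyloxy)benzoyl]oxy}-2-methoxy-6-methylbenzoate | Cc1cc(O[Si](C(C)C)(C(C)C)C(C)C)cc(O)c1C(=O)Oc1cc(C)c(C(=O)OCc2ccccc2)c(OC)c1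
A6 | alternative 3 | benzyl 4-{[(2E)-5-diazo-3-methyl-4-oxopent-2-enoyl]oxy}-2-methoxy-6-methylbenzoate | COc1cc(OC(=O)/C=C(\C)C(=O)C=[N+]=[N-])cc(C)c1C(=O)OCc1ccccc1
A7 | alternative 3 | (triisopropylsilyloxy)ethyne | C#CO[Si](C(C)C)(C(C)C)C(C)C
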